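**Remark.** The target has no stereocentre and is drawn as one enol tautomer; tautomers of the intermediates are a matter of drawing. Ring A atom numbers follow the triketone form, 2-butanoyl-4,4-dimethylcyclohexane-1,3,5-trione: C2 carries the butanoyl group, C4 the two methyl groups, C6 the CH2 bridge.

## Retrosynthetic overview

1. The target is five rings A–B–C–B'–A' joined by four CH2 bridges (A, A' = butyrylfilicinic acid; B, C, B' = butanoylphloroglucinol). The two outer bridges are cut last, at ring A C6, to a three-ring bis-Mannich base and two butyrylfilicinic acids (o-quinone methide Michael addition).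
2. The core B–C–B' is cut at the two inner bridges to the bis-Mannich base of butanoylphloroglucinol (ring C) and two more butanoylphloroglucinols. The aromatic rings are not built; they come from phloroglucinol.
3. Ring A is the only ring that is formed. A [3+3] α,α'-annulation joins malonyl dichloride (C1–C2–C3) to the silyl enol ether of 3-methylbutan-2-one (C4–C5–C6), making C3–C4 at the quaternary carbon and C1–C6 in one operation; C2 is then butanoylated.
4. Enabling feature: ring A is a non-aromatic 1,3,5-trione. Its C5 carbonyl has the gem-dimethyl carbon C4 and the bridge-bearing carbon C6 as its two α-carbons, and C1 and C3 are the two acyl carbons of a malonyl unit. The ring is therefore ketone plus malonyl in natural polarity, and the quaternary C4 fixes the order of the two acylations.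
5. Order of ring formation: ring A in step 2 (used twice in step 8); rings B, C, B' are preformed.

Key step: step 2

## Route

Step 1
Reactants: 1 3-methylbut-3-en-2-one
Product: 2 triethyl[(3-methylbut-2-en-2-yl)oxy]silane
Conditions: Et3SiH (1.1 equiv), RhCl(PPh3)3 (0.5 mol%), toluene, 50 °C; distillation
Reagents that add atoms: triethylsilane, CC[SiH](CC)CC
Why: Rhodium-catalysed conjugate (1,4-) hydrosilylation of an α-methylene ketone puts hydride on the terminal CH2 and silicon on oxygen, so the tetrasubstituted silyl enol ether should form regiospecifically without thermodynamic enolisation, and no alkene geometry arises because the new alkene carbon carries two methyl groups.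

Step 2
Reactants: 2 triethyl[(3-methylbut-2-en-2-yl)oxy]silane; 3 malonyl dichloride
Product: 6 filicinic acid, via acyl chloride 4 (not isolated), via silyl enol ether 5 (not isolated)
Conditions: 3 (1.3 equiv), Et2O, −20 °C → rt; then 2 M aq KOH, BnEt3NCl (cat.), rt; then HCl to pH 1
Reagents that add atoms: none
Why: Malonyl dichloride (directly or as chlorocarbonylketene after loss of HCl) C-acylates the fully substituted nucleophilic carbon of 2, which forms the C3–C4 bond and the quaternary gem-dimethyl carbon; the resulting silyloxocarbenium ion has no hydrogen on that side and can only lose a proton from the methyl group, giving the transposed terminal silyl enol ether 4 with the second acid chloride in reach. Its terminal carbon then attacks that acid chloride in a 6-(enolexo)-exo-trig C-acylation that forms the C1–C6 bond and closes ring A as the vinylogous silyl ester 5, and aqueous KOH under phase transfer should cleave the silyl group and any O-acylated material to give 6 as its enolate. The closest known reaction is the Effenberger α,α'-annulation of methyl or silyl enol ethers with malonyl dichloride, which builds cyclohexane-1,3,5-triones with quaternary α-carbons in bicyclo[3.3.1]nonane-2,4,9-trione syntheses. No stereocentre is formed. The step needs C,C- instead of C,O-annulation and first acylation at C4 instead of C6: the regiodefined tetrasubstituted enol ether fixes the order of events, and closure through oxygen would give only a non-aromatic exo-methylene enol lactone, whereas closure through carbon gives the enol-stabilised trione.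

Step 3
Reactants: 6 filicinic acid
Product: 7 butyrylfilicinic acid
Conditions: butyric acid (1.05 equiv), DCC (1.1 equiv), DMAP, CH2Cl2, 0 °C → rt; dilute HCl wash
Reagents that add atoms: butyric acid, CCCC(=O)O
Why: Steglich-type O-acylation of the enolised trione followed by DMAP-mediated O-to-C acyl migration (the standard one-pot C-acylation of cyclic 1,3-diones) should give the chelated β-triketone at C2; C2 and C6 of 6 are equivalent by the mirror plane through C1 and C4, so a single mono-acyl product results, and the first acyl group deactivates the ring toward a second acylation.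

Step 4
Reactants: 8 phloroglucinol
Product: 9 1-(2,4,6-trihydroxyphenyl)butan-1-one
Conditions: butyryl chloride (1.0 equiv), AlCl3 (3.5 equiv), CH2Cl2/MeNO2, 0 → 40 °C; ice/HCl
Reagents that add atoms: butyryl chloride, CCCC(Cl)=O
Why: Friedel–Crafts acylation of the very electron-rich arene should stop after one acyl group because the chelated aryl ketone deactivates the ring.

Step 5
Reactants: 9 1-(2,4,6-trihydroxyphenyl)butan-1-one
Product: 10 1-{3,5-bis[(dimethylamino)methyl]-2,4,6-trihydroxyphenyl}butan-1-one
Conditions: 37% aq CH2O (2.5 equiv), 40% aq Me2NH (2.5 equiv), EtOH, 0 °C → rt; filtration of the zwitterion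
Reagents that add atoms: formaldehyde, C=O; dimethylamine, CNC
Why: Phenolic Mannich aminomethylation occurs at both remaining ring positions, each activated by three hydroxyl groups, and excess reagent drives it to the bis-Mannich base.

Step 6
Reactants: 10 1-{3,5-bis[(dimethylamino)methyl]-2,4,6-trihydroxyphenyl}butan-1-one; 9 1-(2,4,6-trihydroxyphenyl)butan-1-one (8 equiv, excess recovered)
Product: 11 1-{3,5-bis[(3-butanoyl-2,4,6-trihydroxyphenyl)methyl]-2,4,6-trihydroxyphenyl}butan-1-one
Conditions: 1,4-dioxane, 100 °C, N2 stream
Reagents that add atoms: none
Why: Thermal loss of Me2NH from each phenolic Mannich unit gives an o-quinone methide that is captured by a free ring CH of 9 (Michael addition, then re-aromatisation), and the large excess of 9 suppresses chain extension.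

Step 7
Reactants: 11 1-{3,5-bis[(3-butanoyl-2,4,6-trihydroxyphenyl)methyl]-2,4,6-trihydroxyphenyl}butan-1-one
Product: 12 1-{3,5-bis({3-butanoyl-5-[(dimethylamino)methyl]-2,4,6-trihydroxyphenyl}methyl)-2,4,6-trihydroxyphenyl}butan-1-one
Conditions: 37% aq CH2O (3 equiv), 40% aq Me2NH (3 equiv), EtOH/THF, 0 °C → rt
Reagents that add atoms: formaldehyde, C=O; dimethylamine, CNC
Why: The Mannich reaction can only occur at the two equivalent free CH positions of the outer rings, so excess reagent gives the bis-Mannich base without a selectivity problem.

Step 8
Reactants: 12 1-{3,5-bis({3-butanoyl-5-[(dimethylamino)methyl]-2,4,6-trihydroxyphenyl}methyl)-2,4,6-trihydroxyphenyl}butan-1-one; 7 butyrylfilicinic acid (2.4 equiv)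
Product: 13 pentaalbaspidin BBBBB
Conditions: 1,4-dioxane, 90 °C, N2 stream; dilute HCl wash; crystallisation
Reagents that add atoms: none
Why: Twofold o-quinone methide formation from 12 and Michael addition of the C6–H enol carbon of 7 should give both outer bridges cleanly, because every ring carbon of 12 is substituted and 7 is the only carbon nucleophile present.

## Compound list

1 | 3-methylbut-3-en-2-one | CC(=C)C(C)=O | starting material
2 | triethyl[(3-methylbut-2-en-2-yl)oxy]silane | CC(C)=C(C)O[Si](CC)(CC)CC | intermediate
3 | malonyl dichloride (propanedioyl dichloride) | O=C(Cl)CC(Cl)=O | starting material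
4 | 4,4-dimethyl-3-oxo-5-[(triethylsilyl)oxy]hex-5-enoyl chloride | C=C(O[Si](CC)(CC)CC)C(C)(C)C(=O)CC(Cl)=O | intermediate
5 | 6,6-dimethyl-5-[(triethylsilyl)oxy]cyclohex-4-ene-1,3-dione | CC[Si](CC)(CC)OC1=CC(=O)CC(=O)C1(C)C | intermediate
6 | filicinic acid (3,5-dihydroxy-4,4-dimethylcyclohexa-2,5-dien-1-one) | CC1(C)C(O)=CC(=O)C=C1O | intermediate
7 | butyrylfilicinic acid (2-butanoyl-3,5-dihydroxy-6,6-dimethylcyclohexa-2,4-dien-1-one) | CCCC(=O)C1=C(O)C=C(O)C(C)(C)C1=O | intermediate
8 | phloroglucinol (benzene-1,3,5-triol) | Oc1cc(O)cc(O)c1 | starting material
9 | 1-(2,4,6-trihydroxyphenyl)butan-1-one | CCCC(=O)c1c(O)cc(O)cc1O | intermediate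
10 | 1-{3,5-bis[(dimethylamino)methyl]-2,4,6-trihydroxyphenyl}butan-1-one | CCCC(=O)c1c(O)c(CN(C)C)c(O)c(CN(C)C)c1O | intermediate
11 | 1-{3,5-bis[(3-butanoyl-2,4,6-trihydroxyphenyl)methyl]-2,4,6-trihydroxyphenyl}butan-1-one | CCCC(=O)c1c(O)c(Cc2c(O)cc(O)c(C(=O)CCC)c2O)c(O)c(Cc2c(O)cc(O)c(C(=O)CCC)c2O)c1O | intermediate
12 | 1-{3,5-bis({3-butanoyl-5-[(dimethylamino)methyl]-2,4,6-trihydroxyphenyl}methyl)-2,4,6-trihydroxyphenyl}butan-1-one | CCCC(=O)c1c(O)c(Cc2c(O)c(CN(C)C)c(O)c(C(=O)CCC)c2O)c(O)c(Cc2c(O)c(CN(C)C)c(O)c(C(=O)CCC)c2O)c1O | intermediate
13 | pentaalbaspidin BBBBB | CCCC(=O)C1=C(O)C(Cc2c(O)c(Cc3c(O)c(Cc4c(O)c(CC5=C(O)C(C)(C)C(=O)C(C(=O)CCC)=C5O)c(O)c(C(=O)CCC)c4O)c(O)c(C(=O)CCC)c3O)c(O)c(C(=O)CCC)c2O)=C(O)C(C)(C)C1=O | target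

## Step count and risks

Total step count: 8. Longest linear sequence: 5 steps (steps 4, 5, 6, 7, 8 from phloroglucinol); the ring A branch (steps 1–3) joins at step 8.

Steps most likely to fail:

**Step 2 (key step).** The second ring bond may close through oxygen instead of carbon, or the silyl group may be lost early, so that enol lactone and open-chain acid material form and little trione is obtained. The fallback sets out from 9 and comes back at 7. It is the classical dearomative gem-dimethylation of an acylphloroglucinol: 9 is treated with iodomethane (about 2 equiv) and NaOMe in MeOH at 0 °C to room temperature, and 7 is separated from mono- and trimethylated material by crystallisation. Ring A is then taken from phloroglucinol instead of being built, steps 1–3 are not needed, and no new compound is made (F0).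

**Step 6.** The product and the two-ring intermediate keep nucleophilic ring positions and may compete with 9 for the quinone methide, giving chain extension to higher oligomers. The fallback sets out from 9 and comes back at 13, forming the bridges from the outside in.
- 9 is mono-aminomethylated (CH2O and Me2NH, 1 equiv each, EtOH, 0 °C) to 1-{3-[(dimethylamino)methyl]-2,4,6-trihydroxyphenyl}butan-1-one F1.
- F1 is heated with a slight excess of 7 (dioxane, 90 °C) to the two-ring compound 2-butanoyl-4-[(3-butanoyl-2,4,6-trihydroxyphenyl)methyl]-3,5-dihydroxy-6,6-dimethylcyclohexa-2,4-dien-1-one F2, which has a single free ring position.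
- Two equivalents of F2 are joined with the bis-Mannich base 10 (dioxane, 90 °C) to give 13 directly, so no nucleophile with two free sites meets a bis-electrophile.

**Step 8.** Under the hot, amine-containing conditions the methylene bridges may cleave reversibly by retro-Michael reaction and exchange ring units, and the second coupling may stay incomplete. The fallback sets out from 7 and 11 and comes back at 13, with the polarity of the coupling reversed.
- 7 is aminomethylated (CH2O, Me2NH, EtOH, 0 °C) to 2-butanoyl-4-[(dimethylamino)methyl]-3,5-dihydroxy-6,6-dimethylcyclohexa-2,4-dien-1-one F3.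
- F3 is a betaine of a vinylogous acid and should lose Me2NH under much milder conditions (AcOH/NaOAc, MeCN, rt to 50 °C) to give the 2-methylene trione.
- Two equivalents of this acceptor are captured by the two free ring CH positions of 11, so the bridged three-ring core is never heated with free amine.

## Further compounds

F0 | step 2 | none | none
F1 | step 6 | 1-{3-[(dimethylamino)methyl]-2,4,6-trihydroxyphenyl}butan-1-one | CCCC(=O)c1c(O)cc(O)c(CN(C)C)c1O
F2 | step 6 | 2-butanoyl-4-[(3-butanoyl-2,4,6-trihydroxyphenyl)methyl]-3,5-dihydroxy-6,6-dimethylcyclohexa-2,4-dien-1-one | CCCC(=O)C1=C(O)C(Cc2c(O)cc(O)c(C(=O)CCC)c2O)=C(O)C(C)(C)C1=O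
F3 | step 8 | 2-butanoyl-4-[(dimethylamino)methyl]-3,5-dihydroxy-6,6-dimethylcyclohexa-2,4-dien-1-one | CCCC(=O)C1=C(O)C(CN(C)C)=C(O)C(C)(C)C1=O
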